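**Retrosynthetic overview**

1. Ring labels: rings A (2,4-dihydroxy-6-methylphenyl) and B share the left carbonyl, rings C and D (4-hydroxy-2-methoxy-6-methylphenyl) the right one. On rings B and C, position 1 carries the CH2 bridge, 2 OMe, 3 H, 4 OH, 5 the aroyl group, 6 OH; on rings A and D, position 1 carries the carbonyl and 2 the methyl.
2. The last skeletal bond joins position 1 of ring B to the bridging CH2: ring B of the deprotected left benzophenone adds to the ortho-quinone methide of ring C (exocyclic methylene at position 1, carbonyl at position 6). The quinone methide is stored as its dimethylamine adduct (Mannich base), because a free salicyl alcohol on so electron-rich a ring would ionise on handling.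
3. Structural feature used: the left carbonyl carbon is wedged between position 1 of ring A and position 5 of ring B, both of which carry two ortho substituents, and ring B without its bridge is a threefold-symmetric 1,3,5-trioxygenated benzene. Both bonds to that carbon are therefore cut at once, back to the ring A iodide, CO and 1,3,5-trimethoxybenzene.
4. Right ketone: ring D must keep an ortho methoxy group, so chelation-directed demethylation cannot be used on that half. The bond from position 5 of ring C to the carbonyl comes from addition of a ring C aryllithium (lithiated between two methoxymethyl ethers) to the ring D aldehyde, then oxidation.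
5. No ring is formed anywhere; the four benzene rings are bought (orcinol, 1,3,5-trimethoxybenzene, 5-methoxyresorcinol, orsellinaldehyde). Order of events: left ketone, right ketone, bridge, final hydrogenolysis.

Key step: step 3

Assumption: orsellinaldehyde and 5-methoxyresorcinol are treated as catalogue compounds; the target has no stereocentre, and the only one met on the way (carbinol 15, racemic) is erased by oxidation.

**Route**

Step 1
Reactants: 1 orcinol (5-methylbenzene-1,3-diol)
Product: 2 1,3-bis(benzyloxy)-5-methylbenzene
Conditions: BnBr (2.3 equiv), K2CO3 (3 equiv), DMF, rt → 60 °C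
Reagents that add atoms: benzyl bromide, BrCc1ccccc1
Why: Double Williamson etherification of the two phenols with a reactive benzylic halide under carbonate base is routine and leaves the ring carbons untouched.

Step 2
Reactants: 2 1,3-bis(benzyloxy)-5-methylbenzene
Product: 3 1,5-bis(benzyloxy)-2-iodo-3-methylbenzene
Conditions: N-iodosuccinimide (1.05 equiv), CF3CO2H (cat.), MeCN, 0 °C → rt
Reagents that add atoms: N-iodosuccinimide, O=C1CCC(=O)N1I
Why: Electrophilic aromatic iodination should go to the position next to the methyl group, which is para to one benzyloxy group, ortho to the other and less crowded than the site between the two benzyloxy groups, and the two such positions are equivalent by symmetry.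

Step 3
Reactants: 3 1,5-bis(benzyloxy)-2-iodo-3-methylbenzene, 4 carbon monoxide, 5 1,3,5-trimethoxybenzene (3 equiv)
Product: 7 [2,4-bis(benzyloxy)-6-methylphenyl](2,4,6-trimethoxyphenyl)methanone, via aroyl triflate 6 (not isolated)
Conditions: Pd(P(t-Bu)3)2 (5 mol %), AgOSO2CF3 (1.3 equiv), 2,6-di-tert-butylpyridine (1.3 equiv), CO (4 atm), ClCH2CH2Cl, 60 °C
Reagents that add atoms: none
Why: Zerovalent palladium bearing one P(t-Bu)3 inserts into the C–I bond of 3, migratory insertion of CO gives the aroylpalladium iodide, AgOSO2CF3 removes iodide as silver iodide, and the bulk of the phosphine drives reductive elimination of aroyl triflate 6. With two ortho substituents and two donor oxygens, 6 ionises readily to a linear acylium ion that has little steric demand at carbon and acylates 5 by ordinary electrophilic aromatic substitution, while 2,6-di-tert-butylpyridine holds the liberated CF3SO3H so that the benzyl ethers are not cleaved. The closest known reaction type is the palladium-catalysed carbonylative C–H acylation of electron-rich arenes with aryl iodides through aroyl triflates made in situ, a catalytic Friedel–Crafts acylation, applied here to a 2,6-disubstituted iodide. No ring is closed and no stereocentre is created, the two bonds of the carbonyl carbon to position 1 of ring A and to position 5 of ring B being formed in one operation. Only monoacylation is required: the three C–H positions of 5 are equivalent, so there is no regiochemical choice, the first ketone deactivates the ring towards a second acylation, and the excess of 5 outcompetes the unactivated phenyl rings of the benzyl ethers.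

Step 4
Reactants: 7 [2,4-bis(benzyloxy)-6-methylphenyl](2,4,6-trimethoxyphenyl)methanone
Product: 8 (2,4-dihydroxy-6-methylphenyl)(2,6-dihydroxy-4-methoxyphenyl)methanone
Conditions: BCl3 (10 equiv), pentamethylbenzene (6 equiv), CH2Cl2, −78 °C → rt; then H2O
Reagents that add atoms: none
Why: Lewis-acid ether cleavage, in which BCl3 removes the aryl benzyl ethers at low temperature with pentamethylbenzene trapping the benzyl cations and, on warming, is delivered by chelation to the ketone oxygen onto the two flanking methyl ethers of ring B, whereas the para methoxy group has no neighbouring carbonyl to deliver boron and should remain.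

Step 5
Reactants: 9 5-methoxyresorcinol (5-methoxybenzene-1,3-diol)
Product: 10 1-methoxy-3,5-bis(methoxymethoxy)benzene
Conditions: MeOCH2Cl (2.5 equiv), i-Pr2NEt (3 equiv), CH2Cl2, 0 °C → rt
Reagents that add atoms: chloromethyl methyl ether, COCCl
Why: O-alkylation of both phenols with the reactive α-chloro ether (methoxymethyl protection) installs two strong ortho-directing groups for the metalation in step 8.

Step 6
Reactants: 11 orsellinaldehyde (2,4-dihydroxy-6-methylbenzaldehyde)
Product: 12 4-(benzyloxy)-2-hydroxy-6-methylbenzaldehyde
Conditions: BnBr (1.05 equiv), K2CO3 (1.1 equiv), acetone, rt → 40 °C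
Reagents that add atoms: benzyl bromide, BrCc1ccccc1
Why: Regioselective Williamson etherification, since the 2-hydroxyl is held in a hydrogen bond to the aldehyde and is the less acidic one, so one equivalent of benzyl bromide should alkylate the 4-hydroxyl.

Step 7
Reactants: 12 4-(benzyloxy)-2-hydroxy-6-methylbenzaldehyde
Product: 13 4-(benzyloxy)-2-methoxy-6-methylbenzaldehyde
Conditions: MeI (2 equiv), K2CO3 (2 equiv), DMF, 40 °C
Reagents that add atoms: iodomethane, CI
Why: Williamson methylation of the remaining chelated phenol with excess iodomethane in a dipolar solvent fixes the ortho methoxy group of ring D before any ketone exists.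

Step 8
Reactants: 10 1-methoxy-3,5-bis(methoxymethoxy)benzene (1.2 equiv), 13 4-(benzyloxy)-2-methoxy-6-methylbenzaldehyde
Product: 15 rac-[4-(benzyloxy)-2-methoxy-6-methylphenyl][4-methoxy-2,6-bis(methoxymethoxy)phenyl]methanol, via aryllithium 14 (not isolated)
Conditions: n-BuLi (1.15 equiv), THF, 0 °C; then 13, −78 → 0 °C; aq. NH4Cl
Reagents that add atoms: none
Why: Directed ortho-metalation takes place at the carbon between the two methoxymethoxy groups, the most acidified and best chelated site, and the aryllithium then undergoes 1,2-addition to the non-enolisable aldehyde, the carbinol centre being formed without control (racemate) and erased in step 9.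

Step 9
Reactants: 15 rac-[4-(benzyloxy)-2-methoxy-6-methylphenyl][4-methoxy-2,6-bis(methoxymethoxy)phenyl]methanol
Product: 16 [4-(benzyloxy)-2-methoxy-6-methylphenyl][4-methoxy-2,6-bis(methoxymethoxy)phenyl]methanone
Conditions: IBX (2-iodoxybenzoic acid, 2 equiv), EtOAc, 75 °C
Reagents that add atoms: none
Why: Oxidation of a doubly benzylic secondary alcohol to the diaryl ketone with the hypervalent iodine oxidant IBX runs under neutral conditions that spare the methoxymethyl and benzyl ethers.

Step 10
Reactants: 16 [4-(benzyloxy)-2-methoxy-6-methylphenyl][4-methoxy-2,6-bis(methoxymethoxy)phenyl]methanone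
Product: 17 [4-(benzyloxy)-2-methoxy-6-methylphenyl](2,6-dihydroxy-4-methoxyphenyl)methanone
Conditions: HCl (3 M aq.), MeOH/THF, 45 °C
Reagents that add atoms: none
Why: Acid-catalysed acetal cleavage (solvolysis of the methoxymethyl ethers) frees the two ring C phenols while methyl and benzyl ethers are inert, methanol capturing the oxocarbenium ion as dimethoxymethane so that it does not alkylate the ring.

Step 11
Reactants: 17 [4-(benzyloxy)-2-methoxy-6-methylphenyl](2,6-dihydroxy-4-methoxyphenyl)methanone
Product: 18 [4-(benzyloxy)-2-methoxy-6-methylphenyl]{3-[(dimethylamino)methyl]-2,6-dihydroxy-4-methoxyphenyl}methanone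
Conditions: CH2=NMe2 I (1.05 equiv), Et3N (1.1 equiv), CH2Cl2, 0 °C → rt
Reagents that add atoms: dimethyl(methylidene)ammonium iodide, C=[N+](C)C.[I-]
Why: Phenolic Mannich reaction with the preformed iminium salt, in which only ring C carries free hydroxyls, its two open positions are equivalent, and one equivalent of this mild electrophile should stop at the mono-aminomethyl compound.

Step 12
Reactants: 18 [4-(benzyloxy)-2-methoxy-6-methylphenyl]{3-[(dimethylamino)methyl]-2,6-dihydroxy-4-methoxyphenyl}methanone, 8 (2,4-dihydroxy-6-methylphenyl)(2,6-dihydroxy-4-methoxyphenyl)methanone (3 equiv)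
Product: 20 [3-({3-[4-(benzyloxy)-2-methoxy-6-methylbenzoyl]-2,4-dihydroxy-6-methoxyphenyl}methyl)-2,6-dihydroxy-4-methoxyphenyl](2,4-dihydroxy-6-methylphenyl)methanone, via ortho-quinone methide 19 (not isolated)
Conditions: 1,4-dioxane, 100 °C, slow stream of nitrogen
Reagents that add atoms: none
Why: Thermal loss of dimethylamine from the phenolic Mannich base gives the ortho-quinone methide, which undergoes conjugate addition (a Friedel–Crafts-type alkylation) by ring B of 8, the ring with three oxygen donors and two equivalent open positions, the excess of 8 suppressing self-condensation and double alkylation.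

Step 13
Reactants: 20, the 4-O-benzyl ether (ring D) of the target
Product: 21 [3-({2,4-dihydroxy-3-[4-hydroxy-2-methoxy-6-methylbenzoyl]-6-methoxyphenyl}methyl)-2,6-dihydroxy-4-methoxyphenyl](2,4-dihydroxy-6-methylphenyl)methanone (CNP0596095.0)
Conditions: H2 (1 atm), Pd/C, EtOAc/MeOH, rt
Reagents that add atoms: none
Why: Catalytic hydrogenolysis of the single aryl benzyl ether releases the ring D phenol, the diarylmethane and the hindered, hydrogen-bonded diaryl ketones being inert under these mild conditions.

**Compound list**

1 | orcinol | Cc1cc(O)cc(O)c1 | starting material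
2 | 1,3-bis(benzyloxy)-5-methylbenzene | Cc1cc(OCc2ccccc2)cc(OCc2ccccc2)c1 | intermediate
3 | 1,5-bis(benzyloxy)-2-iodo-3-methylbenzene | Cc1cc(OCc2ccccc2)cc(OCc2ccccc2)c1I | intermediate
4 | carbon monoxide | [C-]#[O+] | starting material
5 | 1,3,5-trimethoxybenzene | COc1cc(OC)cc(OC)c1 | starting material
6 | 2,4-bis(benzyloxy)-6-methylbenzoyl trifluoromethanesulfonate (not isolated) | Cc1cc(OCc2ccccc2)cc(OCc2ccccc2)c1C(=O)OS(=O)(=O)C(F)(F)F | intermediate
7 | [2,4-bis(benzyloxy)-6-methylphenyl](2,4,6-trimethoxyphenyl)methanone | COc1cc(OC)c(C(=O)c2c(C)cc(OCc3ccccc3)cc2OCc3ccccc3)c(OC)c1 | intermediate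
8 | (2,4-dihydroxy-6-methylphenyl)(2,6-dihydroxy-4-methoxyphenyl)methanone | COc1cc(O)c(C(=O)c2c(C)cc(O)cc2O)c(O)c1 | intermediate
9 | 5-methoxyresorcinol | COc1cc(O)cc(O)c1 | starting material
10 | 1-methoxy-3,5-bis(methoxymethoxy)benzene | COCOc1cc(OC)cc(OCOC)c1 | intermediate
11 | orsellinaldehyde (2,4-dihydroxy-6-methylbenzaldehyde) | Cc1cc(O)cc(O)c1C=O | starting material
12 | 4-(benzyloxy)-2-hydroxy-6-methylbenzaldehyde | Cc1cc(OCc2ccccc2)cc(O)c1C=O | intermediate
13 | 4-(benzyloxy)-2-methoxy-6-methylbenzaldehyde | COc1cc(OCc2ccccc2)cc(C)c1C=O | intermediate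
14 | [4-methoxy-2,6-bis(methoxymethoxy)phenyl]lithium (not isolated) | [Li]c1c(OCOC)cc(OC)cc1OCOC | intermediate
15 | rac-[4-(benzyloxy)-2-methoxy-6-methylphenyl][4-methoxy-2,6-bis(methoxymethoxy)phenyl]methanol | COCOc1cc(OC)cc(OCOC)c1C(O)c1c(C)cc(OCc2ccccc2)cc1OC | intermediate
16 | [4-(benzyloxy)-2-methoxy-6-methylphenyl][4-methoxy-2,6-bis(methoxymethoxy)phenyl]methanone | COCOc1cc(OC)cc(OCOC)c1C(=O)c1c(C)cc(OCc2ccccc2)cc1OC | intermediate
17 | [4-(benzyloxy)-2-methoxy-6-methylphenyl](2,6-dihydroxy-4-methoxyphenyl)methanone | COc1cc(O)c(C(=O)c2c(C)cc(OCc3ccccc3)cc2OC)c(O)c1 | intermediate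
18 | [4-(benzyloxy)-2-methoxy-6-methylphenyl]{3-[(dimethylamino)methyl]-2,6-dihydroxy-4-methoxyphenyl}methanone | COc1cc(O)c(C(=O)c2c(C)cc(OCc3ccccc3)cc2OC)c(O)c1CN(C)C | intermediate
19 | 2-[4-(benzyloxy)-2-methoxy-6-methylbenzoyl]-3-hydroxy-5-methoxy-6-methylidenecyclohexa-2,4-dien-1-one (not isolated) | C=C1C(OC)=CC(O)=C(C(=O)c2c(C)cc(OCc3ccccc3)cc2OC)C1=O | intermediate
20 | [3-({3-[4-(benzyloxy)-2-methoxy-6-methylbenzoyl]-2,4-dihydroxy-6-methoxyphenyl}methyl)-2,6-dihydroxy-4-methoxyphenyl](2,4-dihydroxy-6-methylphenyl)methanone | COc1cc(O)c(C(=O)c2c(C)cc(O)cc2O)c(O)c1Cc1c(OC)cc(O)c(C(=O)c2c(C)cc(OCc3ccccc3)cc2OC)c1O | intermediate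
21 | CNP0596095.0, [3-({2,4-dihydroxy-3-[4-hydroxy-2-methoxy-6-methylbenzoyl]-6-methoxyphenyl}methyl)-2,6-dihydroxy-4-methoxyphenyl](2,4-dihydroxy-6-methylphenyl)methanone | COc1cc(O)c(C(=O)c2c(C)cc(O)cc2O)c(O)c1Cc1c(OC)cc(O)c(C(=O)c2c(C)cc(O)cc2OC)c1O | target

**Step count and risks**

Total steps: 13. Longest linear sequence: 8 steps (steps 6, 7, 8, 9, 10, 11, 12, 13, from orsellinaldehyde 11).

Steps most likely to fail:

Step 3. The doubly ortho-substituted arylpalladium may take up CO or release the aroyl triflate too slowly, so that the catalyst stalls or the iodide is simply reduced. The acylium ion or the acid may also strip the neighbouring benzyl ether. The fallback sets out from 3. Iodine–lithium exchange with n-BuLi in THF at −78 °C should give [2,4-bis(benzyloxy)-6-methylphenyl]lithium F1. This is added to commercial 2,4,6-trimethoxybenzaldehyde to give racemic [2,4-bis(benzyloxy)-6-methylphenyl](2,4,6-trimethoxyphenyl)methanol F2. Oxidation of the carbinol with IBX in EtOAc comes back to the route at 7.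

Step 4. Once boron is chelated between the first liberated phenol and the ketone, cleavage of the second ortho methyl ether of ring B may stall, and benzyl cations that escape the scavenger may alkylate the electron-rich rings. The fallback sets out from 7 and separates the two tasks. Hydrogenolysis (H2, Pd/C, EtOAc) should give (2,4-dihydroxy-6-methylphenyl)(2,4,6-trimethoxyphenyl)methanone F3. Treatment with AlCl3 in chlorobenzene at 90 °C, the classical aluminium-chelate bis-ortho-demethylation of 2,4,6-trimethoxyaryl ketones, then comes back to the route at 8.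

Step 12. The quinone methide may be captured by the open ring C position of a second molecule of 18 (oligomerisation), by ring A of 8 instead of ring B, or by the product itself (double alkylation). The fallback reverses the roles of the two halves and sets out from 8. Aminomethylation with CH2=NMe2 I and Et3N, which as a weak electrophile should pick the most nucleophilic ring, gives {3-[(dimethylamino)methyl]-2,6-dihydroxy-4-methoxyphenyl}(2,4-dihydroxy-6-methylphenyl)methanone F4. Heating this with an excess of 17 in dioxane releases 2-(2,4-dihydroxy-6-methylbenzoyl)-3-hydroxy-5-methoxy-6-methylidenecyclohexa-2,4-dien-1-one F5. Ring C of 17, its only nucleophilic ring, captures it, and the route is rejoined at 20.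

**Further compounds**

F1 | step 3 | [2,4-bis(benzyloxy)-6-methylphenyl]lithium | [Li]c1c(C)cc(OCc2ccccc2)cc1OCc1ccccc1
F2 | step 3 | rac-[2,4-bis(benzyloxy)-6-methylphenyl](2,4,6-trimethoxyphenyl)methanol | COc1cc(OC)c(C(O)c2c(C)cc(OCc3ccccc3)cc2OCc3ccccc3)c(OC)c1
F3 | step 4 | (2,4-dihydroxy-6-methylphenyl)(2,4,6-trimethoxyphenyl)methanone | COc1cc(OC)c(C(=O)c2c(C)cc(O)cc2O)c(OC)c1
F4 | step 12 | {3-[(dimethylamino)methyl]-2,6-dihydroxy-4-methoxyphenyl}(2,4-dihydroxy-6-methylphenyl)methanone | COc1cc(O)c(C(=O)c2c(C)cc(O)cc2O)c(O)c1CN(C)C
F5 | step 12 | 2-(2,4-dihydroxy-6-methylbenzoyl)-3-hydroxy-5-methoxy-6-methylidenecyclohexa-2,4-dien-1-one | C=C1C(OC)=CC(O)=C(C(=O)c2c(C)cc(O)cc2O)C1=O
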